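**Retrosynthetic overview**
1. Target ⇐ acid-triggered MOM loss and cyclodehydration of the enolised keto-aldehyde 19; the 4-pyranone is the only ring made, and it is made last.
2. 19 ⇐ 1,3-diol 17 ⇐ β-hydroxy ester 16; the ester carbon becomes C2.
3. Key C–C bond (future C3–C4): aldol addition of the lithium enolate of the B-ring tert-butyl arylacetate 12 to the A-ring aldehyde 14.
4. 12 ⇐ aryl bromide 11 by Pd-catalysed α-arylation of a zinc ester enolate.
5. 11 ⇐ 4-bromoresorcinol by two aromatic Claisen rearrangements: O-(1,1-dimethylallyl) gives the 3'-prenyl group, then O-prenyl gives the 5'-(1,1-dimethylallyl) group, with Br blocking C1'.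

Assumption: the target has no stereocentre, so there is nothing to set; the transient stereocentres in 4, 9 and 16–19 are carried as racemates or diastereomer mixtures and are destroyed before the end.

Abbreviation used in names: Ar = 2,4-bis(methoxymethoxy)-5-(2-methylbut-3-en-2-yl)-3-(3-methylbut-2-en-1-yl)phenyl.

**Step 1**
Reactants: 1 4-bromoresorcinol
Product: 2 2-bromo-5-{[tri(propan-2-yl)silyl]oxy}phenol
Conditions: TIPSCl (1.05 equiv), imidazole, CH2Cl2, 0 °C to rt
Reagents that add atoms: chlorotri(propan-2-yl)silane (TIPSCl), CC(C)[Si](Cl)(C(C)C)C(C)C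
Why: Regioselective O-silylation; the bulky silyl chloride should take the unhindered OH para to Br in preference to the OH flanked by Br.

**Step 2**
Reactants: 2 2-bromo-5-{[tri(propan-2-yl)silyl]oxy}phenol
Product: 3 [4-bromo-3-(2-methylbut-3-en-2-yloxy)phenoxy]tri(propan-2-yl)silane
Conditions: Pd(PPh3)4 (3 mol%), THF, 0 °C to rt
Reagents that add atoms: methyl 2-methylbut-3-en-2-yl carbonate, COC(=O)OC(C)(C)C=C
Why: Tsuji–Trost O-allylation; the phenoxide attacks the more substituted terminus of the π-(1,1-dimethylallyl)palladium complex under kinetic control, and the electron-rich aryl bromide is inert to Pd(0)/PPh3 at this temperature.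

**Step 3**
Reactants: 3 [4-bromo-3-(2-methylbut-3-en-2-yloxy)phenoxy]tri(propan-2-yl)silane
Product: 5 6-bromo-2-(3-methylbut-2-en-1-yl)-3-{[tri(propan-2-yl)silyl]oxy}phenol, via ortho-dienone 4 (not isolated)
Conditions: xylenes, 140 °C
Reagents that add atoms: none
Why: Aromatic Claisen rearrangement; the only free ortho carbon lies between the two oxygens, and the [3,3] shift inverts the 1,1-dimethylallyl unit to the linear prenyl group before the dienone tautomerises.

**Step 4**
Reactants: 5 6-bromo-2-(3-methylbut-2-en-1-yl)-3-{[tri(propan-2-yl)silyl]oxy}phenol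
Product: 6 [4-bromo-3-(methoxymethoxy)-2-(3-methylbut-2-en-1-yl)phenoxy]tri(propan-2-yl)silane
Conditions: NaH, MOMCl, THF–DMF, 0 °C to rt
Reagents that add atoms: chloromethyl methyl ether (MOMCl), COCCl
Why: Williamson-type O-alkylation of the sodium phenoxide; the small, hard MOMCl reacts even at this doubly ortho-substituted oxygen.

**Step 5**
Reactants: 6 [4-bromo-3-(methoxymethoxy)-2-(3-methylbut-2-en-1-yl)phenoxy]tri(propan-2-yl)silane
Product: 8 1-bromo-2-(methoxymethoxy)-3-(3-methylbut-2-en-1-yl)-4-[(3-methylbut-2-en-1-yl)oxy]benzene, via tetrabutylammonium phenoxide 7 (not isolated)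
Conditions: TBAF (1.1 equiv), THF, 0 °C; then prenyl bromide, rt
Reagents that add atoms: 1-bromo-3-methylbut-2-ene (prenyl bromide), CC(C)=CCBr
Why: Fluoride desilylation gives a naked phenoxide that undergoes SN2 O-alkylation (Williamson ether synthesis) in the same pot; the MOM ether is untouched.

**Step 6**
Reactants: 8 1-bromo-2-(methoxymethoxy)-3-(3-methylbut-2-en-1-yl)-4-[(3-methylbut-2-en-1-yl)oxy]benzene
Product: 10 4-bromo-3-(methoxymethoxy)-6-(2-methylbut-3-en-2-yl)-2-(3-methylbut-2-en-1-yl)phenol, via ortho-dienone 9 (not isolated)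
Conditions: PhNEt2, 190 °C, sealed tube, Ar, 2 h
Reagents that add atoms: none
Why: Aromatic Claisen rearrangement of an aryl prenyl ether; the other ortho carbon (prenyl) and the para carbon (Br) are blocked, so the [3,3] shift can only deliver the inverted 1,1-dimethylallyl group to the one free ortho position.

**Step 7**
Reactants: 10 4-bromo-3-(methoxymethoxy)-6-(2-methylbut-3-en-2-yl)-2-(3-methylbut-2-en-1-yl)phenol
Product: 11 1-bromo-2,4-bis(methoxymethoxy)-5-(2-methylbut-3-en-2-yl)-3-(3-methylbut-2-en-1-yl)benzene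
Conditions: NaH, MOMCl, DMF, 0 °C to rt
Reagents that add atoms: chloromethyl methyl ether (MOMCl), COCCl
Why: O-alkylation of the hindered sodium phenoxide; capping it also removes the phenol that could cyclise onto either side chain.

**Step 8**
Reactants: 11 1-bromo-2,4-bis(methoxymethoxy)-5-(2-methylbut-3-en-2-yl)-3-(3-methylbut-2-en-1-yl)benzene
Product: 12 tert-butyl 2-[2,4-bis(methoxymethoxy)-5-(2-methylbut-3-en-2-yl)-3-(3-methylbut-2-en-1-yl)phenyl]acetate
Conditions: BrZnCH2CO2t-Bu (1.5 equiv, THF solution), Pd(dba)2 (2 mol%), Q-Phos (2 mol%), THF, rt to 50 °C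
Reagents that add atoms: bromo(2-tert-butoxy-2-oxoethyl)zinc (Reformatsky reagent), CC(C)(C)OC(=O)C[Zn]Br
Why: Pd-catalysed α-arylation of a zinc ester enolate (Reformatsky–Negishi coupling); it runs under neutral conditions that tolerate MOM ethers and both alkenes.

**Step 9**
Reactants: 13 2,4,6-trihydroxybenzaldehyde
Product: 14 2,4,6-tris(methoxymethoxy)benzaldehyde
Conditions: NaH (3.6 equiv), MOMCl (3.6 equiv), DMF, 0 °C to rt
Reagents that add atoms: chloromethyl methyl ether (MOMCl), COCCl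
Why: Exhaustive O-alkylation; the strong base is needed to cap the two hydrogen-bonded ortho hydroxyls, and the hard electrophile gives O- rather than C-alkylation.

**Step 10**
Reactants: 12 tert-butyl 2-[2,4-bis(methoxymethoxy)-5-(2-methylbut-3-en-2-yl)-3-(3-methylbut-2-en-1-yl)phenyl]acetate; 14 2,4,6-tris(methoxymethoxy)benzaldehyde
Product: 16 tert-butyl 2-Ar-3-hydroxy-3-[2,4,6-tris(methoxymethoxy)phenyl]propanoate (syn/anti mixture), via lithium enolate 15 (not isolated)
Conditions: LDA (1.1 equiv), THF, −78 °C; then 14, −78 °C; AcOH quench at −78 °C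
Reagents that add atoms: none
Why: Intermolecular aldol addition of a preformed lithium ester enolate to a non-enolisable aldehyde; the cold quench prevents retro-aldol, and the two new stereocentres are left uncontrolled because both are destroyed later.

**Step 11**
Reactants: 16 tert-butyl 2-Ar-3-hydroxy-3-[2,4,6-tris(methoxymethoxy)phenyl]propanoate
Product: 17 2-Ar-1-[2,4,6-tris(methoxymethoxy)phenyl]propane-1,3-diol (diastereomer mixture)
Conditions: LiAlH4, THF, 0 °C to rt; Fieser work-up; Et3N-deactivated silica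
Reagents that add atoms: none
Why: Hydride reduction of the ester to the primary alcohol; MOM ethers and isolated alkenes are inert to LiAlH4.

**Step 12**
Reactants: 17 2-Ar-1-[2,4,6-tris(methoxymethoxy)phenyl]propane-1,3-diol
Product: 19 2-Ar-3-oxo-3-[2,4,6-tris(methoxymethoxy)phenyl]propanal (racemic; mainly the hydroxymethylene enol), via hydroxy-aldehyde 18 (not isolated)
Conditions: Dess–Martin periodinane (3 equiv), pyridine (10 equiv), CH2Cl2, 0 °C to rt
Reagents that add atoms: none
Why: Double Dess–Martin oxidation of the 1,3-diol to the β-keto-aldehyde; pyridine buffers the acetic acid that would otherwise ionise the electron-rich benzylic carbinol.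

**Step 13**
Reactants: 19 2-Ar-3-oxo-3-[2,4,6-tris(methoxymethoxy)phenyl]propanal
Product: 21 target, via tris-MOM isoflavone 20 (not isolated)
Conditions: HCl (1.25 M in MeOH), THF co-solvent, 45 °C
Reagents that add atoms: none
Why: Acid-catalysed acetal cleavage and cyclodehydration; the carbonyl-flanked MOM ethers go first, so the A-ring phenol closes onto the formyl carbon to give the chromone before the B-ring 2'-OH is freed, and the remaining MOM groups are then solvolysed under conditions mild enough for the two allyl side chains.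

**Compound list**
1 | 4-bromoresorcinol (4-bromobenzene-1,3-diol) | Oc1ccc(Br)c(O)c1 | starting material
2 | 2-bromo-5-{[tri(propan-2-yl)silyl]oxy}phenol | Oc1cc(O[Si](C(C)C)(C(C)C)C(C)C)ccc1Br | intermediate
3 | [4-bromo-3-(2-methylbut-3-en-2-yloxy)phenoxy]tri(propan-2-yl)silane | C=CC(C)(C)Oc1cc(O[Si](C(C)C)(C(C)C)C(C)C)ccc1Br | intermediate
4 | 2-bromo-6-(3-methylbut-2-en-1-yl)-5-{[tri(propan-2-yl)silyl]oxy}cyclohexa-2,4-dien-1-one (racemic) | O=C1C(Br)=CC=C(O[Si](C(C)C)(C(C)C)C(C)C)C1CC=C(C)C | intermediate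
5 | 6-bromo-2-(3-methylbut-2-en-1-yl)-3-{[tri(propan-2-yl)silyl]oxy}phenol | Oc1c(Br)ccc(O[Si](C(C)C)(C(C)C)C(C)C)c1CC=C(C)C | intermediate
6 | [4-bromo-3-(methoxymethoxy)-2-(3-methylbut-2-en-1-yl)phenoxy]tri(propan-2-yl)silane | COCOc1c(Br)ccc(O[Si](C(C)C)(C(C)C)C(C)C)c1CC=C(C)C | intermediate
7 | tetrabutylammonium 4-bromo-3-(methoxymethoxy)-2-(3-methylbut-2-en-1-yl)phenolate | COCOc1c(Br)ccc([O-])c1CC=C(C)C.CCCC[N+](CCCC)(CCCC)CCCC | intermediate
8 | 1-bromo-2-(methoxymethoxy)-3-(3-methylbut-2-en-1-yl)-4-[(3-methylbut-2-en-1-yl)oxy]benzene | COCOc1c(Br)ccc(OCC=C(C)C)c1CC=C(C)C | intermediate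
9 | 4-bromo-3-(methoxymethoxy)-6-(2-methylbut-3-en-2-yl)-2-(3-methylbut-2-en-1-yl)cyclohexa-2,4-dien-1-one (racemic) | O=C1C(CC=C(C)C)=C(OCOC)C(Br)=CC1C(C)(C)C=C | intermediate
10 | 4-bromo-3-(methoxymethoxy)-6-(2-methylbut-3-en-2-yl)-2-(3-methylbut-2-en-1-yl)phenol | COCOc1c(Br)cc(C(C)(C)C=C)c(O)c1CC=C(C)C | intermediate
11 | 1-bromo-2,4-bis(methoxymethoxy)-5-(2-methylbut-3-en-2-yl)-3-(3-methylbut-2-en-1-yl)benzene | COCOc1c(Br)cc(C(C)(C)C=C)c(OCOC)c1CC=C(C)C | intermediate
12 | tert-butyl 2-[2,4-bis(methoxymethoxy)-5-(2-methylbut-3-en-2-yl)-3-(3-methylbut-2-en-1-yl)phenyl]acetate | COCOc1c(CC(=O)OC(C)(C)C)cc(C(C)(C)C=C)c(OCOC)c1CC=C(C)C | intermediate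
13 | 2,4,6-trihydroxybenzaldehyde | O=Cc1c(O)cc(O)cc1O | starting material
14 | 2,4,6-tris(methoxymethoxy)benzaldehyde | COCOc1cc(OCOC)c(C=O)c(OCOC)c1 | intermediate
15 | lithium enolate of 12 (lithium 2-Ar-1-tert-butoxyethen-1-olate) | COCOc1c(C=C(O[Li])OC(C)(C)C)cc(C(C)(C)C=C)c(OCOC)c1CC=C(C)C | intermediate
16 | tert-butyl 2-Ar-3-hydroxy-3-[2,4,6-tris(methoxymethoxy)phenyl]propanoate (syn/anti mixture, racemic) | COCOc1cc(OCOC)c(C(O)C(C(=O)OC(C)(C)C)c2cc(C(C)(C)C=C)c(OCOC)c(CC=C(C)C)c2OCOC)c(OCOC)c1 | intermediate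
17 | 2-Ar-1-[2,4,6-tris(methoxymethoxy)phenyl]propane-1,3-diol (diastereomer mixture, racemic) | COCOc1cc(OCOC)c(C(O)C(CO)c2cc(C(C)(C)C=C)c(OCOC)c(CC=C(C)C)c2OCOC)c(OCOC)c1 | intermediate
18 | 2-Ar-3-hydroxy-3-[2,4,6-tris(methoxymethoxy)phenyl]propanal (diastereomer mixture, racemic) | COCOc1cc(OCOC)c(C(O)C(C=O)c2cc(C(C)(C)C=C)c(OCOC)c(CC=C(C)C)c2OCOC)c(OCOC)c1 | intermediate
19 | 2-Ar-3-oxo-3-[2,4,6-tris(methoxymethoxy)phenyl]propanal (racemic keto form; mainly enol) | COCOc1cc(OCOC)c(C(=O)C(C=O)c2cc(C(C)(C)C=C)c(OCOC)c(CC=C(C)C)c2OCOC)c(OCOC)c1 | intermediate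
20 | 3-Ar-5-hydroxy-7-(methoxymethoxy)-4H-chromen-4-one | COCOc1cc(O)c2c(=O)c(-c3cc(C(C)(C)C=C)c(OCOC)c(CC=C(C)C)c3OCOC)coc2c1 | intermediate
21 | 3-[2,4-dihydroxy-5-(2-methylbut-3-en-2-yl)-3-(3-methylbut-2-en-1-yl)phenyl]-5,7-dihydroxy-4H-chromen-4-one (achiral) | C=CC(C)(C)c1cc(-c2coc3cc(O)cc(O)c3c2=O)c(O)c(CC=C(C)C)c1O | target

**Step count**
Total: 13 steps. Longest linear sequence: 12 steps (steps 1–8, then 10–13); step 9 is the one-step side branch.

**Three steps most likely to fail, with fallbacks**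

Step 6 (Claisen rearrangement to the 1,1-dimethylallyl phenol). The risk is that the hot product phenol goes on to abnormal-Claisen or cyclised products, or that the prenyl ether simply cleaves. The fallback sets out from 8 and comes back at 10, and replaces the direct rearrangement by a trap-and-release sequence in which the free phenol never exists at high temperature. 8 is heated in PhNEt2 at 185 °C with Ac2O and NaOAc so that the phenol is acetylated as it forms, giving 4-bromo-3-(methoxymethoxy)-6-(2-methylbut-3-en-2-yl)-2-(3-methylbut-2-en-1-yl)phenyl acetate F1. F1 is then methanolysed with K2CO3 in MeOH at room temperature to give 10.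

Step 12 (one-pot double oxidation). The risks are dehydration of the ionisation-prone benzylic carbinol and over-oxidation of the 1,3-dicarbonyl product. The fallback sets out from 16 and comes back at 21; it keeps the aldol bond but brings in C2 by the deoxybenzoin route and so bypasses steps 11–13. 16 is oxidised only at the benzylic carbinol (DMP 1.3 equiv, pyridine, CH2Cl2) to tert-butyl 2-Ar-3-oxo-3-[2,4,6-tris(methoxymethoxy)phenyl]propanoate F2. Heating F2 in wet DMSO at 150 °C removes the tert-butoxycarbonyl group and gives the deoxybenzoin 2-Ar-1-[2,4,6-tris(methoxymethoxy)phenyl]ethan-1-one F3. Condensation of F3 with Bredereck's reagent (t-BuOCH(NMe2)2, toluene, 100 °C) gives the enaminone 2-Ar-3-(dimethylamino)-1-[2,4,6-tris(methoxymethoxy)phenyl]prop-2-en-1-one F4. Methanolic HCl at 45 °C then removes the MOM groups and closes the pyranone to give 21.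

Step 13 (global acid deprotection and ring closure). The risk is acid-induced cyclisation of the 3'-prenyl or 5'-(1,1-dimethylallyl) group onto a neighbouring phenol, or benzofuran formation through the B-ring 2'-OH. The fallback sets out from 19 and comes back at 21; it separates ring closure from deprotection and exchanges the acid-labile groups for fluoride-labile ones. 19 is cyclised under buffered conditions (PPTS, MeOH, 40 °C) only as far as 20, which is now isolated. The three remaining MOM ethers of 20 are exchanged for silyl ethers with TESOTf and 2,2'-bipyridyl in CH2Cl2 at 0 °C, with 2,6-lutidine added so that the 5-OH is silylated too. This gives 3-[2,4-bis(triethylsilyloxy)-5-(2-methylbut-3-en-2-yl)-3-(3-methylbut-2-en-1-yl)phenyl]-5,7-bis(triethylsilyloxy)-4H-chromen-4-one F5. F5 is desilylated with TBAF buffered with AcOH in THF at 0 °C to give 21 without any strong Brønsted acid.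

**Further compounds**
F1 | step 6 | 4-bromo-3-(methoxymethoxy)-6-(2-methylbut-3-en-2-yl)-2-(3-methylbut-2-en-1-yl)phenyl acetate | CC(=O)Oc1c(CC=C(C)C)c(OCOC)c(Br)cc1C(C)(C)C=C
F2 | step 12 | tert-butyl 2-Ar-3-oxo-3-[2,4,6-tris(methoxymethoxy)phenyl]propanoate (racemic) | COCOc1cc(OCOC)c(C(=O)C(C(=O)OC(C)(C)C)c2cc(C(C)(C)C=C)c(OCOC)c(CC=C(C)C)c2OCOC)c(OCOC)c1
F3 | step 12 | 2-Ar-1-[2,4,6-tris(methoxymethoxy)phenyl]ethan-1-one | COCOc1cc(OCOC)c(C(=O)Cc2cc(C(C)(C)C=C)c(OCOC)c(CC=C(C)C)c2OCOC)c(OCOC)c1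
F4 | step 12 | 2-Ar-3-(dimethylamino)-1-[2,4,6-tris(methoxymethoxy)phenyl]prop-2-en-1-one | CN(C)C=C(C(=O)c1c(OCOC)cc(OCOC)cc1OCOC)c1cc(C(C)(C)C=C)c(OCOC)c(CC=C(C)C)c1OCOC
F5 | step 13 | 3-[2,4-bis(triethylsilyloxy)-5-(2-methylbut-3-en-2-yl)-3-(3-methylbut-2-en-1-yl)phenyl]-5,7-bis(triethylsilyloxy)-4H-chromen-4-one | CC[Si](CC)(CC)Oc1cc(O[Si](CC)(CC)CC)c2c(=O)c(-c3cc(C(C)(C)C=C)c(O[Si](CC)(CC)CC)c(CC=C(C)C)c3O[Si](CC)(CC)CC)coc2c1
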